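## Plan

- **Numbering.** Ring A is C1 (quaternary, methyl C15), C2, C3, C4 (isopropyl carbinol), C5 (fusion CH). Ring B is C5, C6 (ester carbinol), C7, C8 (spiro-epoxide, CH2 = C14), C9, C10 (diol), C1. α is the face of H5 and β the face of C15.
- **Cuts, in retrosynthetic order.** The epoxide oxygen, C8=C14, the isovalerate, the C4–O bond, O9 and O10, C9=C10, C6–C7, then C1–C5 (ring A traced back to a cyclohexanone) and C1–C10.
- **Enabling feature.** O4 and O6 end a 1,3-diol across C4–C5–C6. C4 is tertiary, and in the 4-deoxy compound H4β and C6 are cis on ring A. A nitrogen radical hung on O6 can therefore take H4β, and its carbonyl oxygen can come back only to that face.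
- **Forward order.** The six-membered ring of (R)-carvone is allylated and contracted to ring A. Ring B follows by aldol addition and ring-closing metathesis. A temporary six-membered carbonate ring forms in the key step, and the oxirane comes last.
- **Stereochemistry.** C4–H comes from carvone, C1 from axial allylation cis to isopropyl, and C5 from equilibration. C6 follows Felkin–Anh addition, and C9/C10 come from osmylation anti to C15. O4 is placed by the tether, and C8 by epoxidation directed by the 9α-hydroxyl.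

Key step: step 13

Remark on the chemistry: the tertiary bromide of the key step is expected as both C4 epimers, which ionise to one cation, so its SMILES leaves C4 open. Bicyclic intermediates that lack C14 are named as 14-nordaucanes with the numbering above.

## Route

Step 1
Reactants: 1 (R)-(−)-carvone
Product: 2 (R)-carvotanacetone [(5R)-2-methyl-5-(propan-2-yl)cyclohex-2-en-1-one]
Conditions: H2 (1 atm), RhCl(PPh3)3 (1 mol %), toluene, rt
Reagents that add atoms: none
Why: Homogeneous hydrogenation with RhCl(PPh3)3 saturates the unhindered 1,1-disubstituted isopropenyl alkene much faster than the conjugated trisubstituted ring alkene, and the stereocentre that becomes C4 is not touched.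

Step 2
Reactants: 2 (R)-carvotanacetone; 3 allyl bromide
Product: 5 (2R,5R)-2-allyl-2-methyl-5-(propan-2-yl)cyclohexan-1-one (allyl cis to isopropyl), via lithium enolate 4 (not isolated)
Conditions: Li (2.1 equiv), t-BuOH (1 equiv), NH3(l)–THF, −78 °C; then 3, −78 to −33 °C
Reagents that add atoms: allyl bromide (3), C=CCBr
Why: Dissolving-metal reduction gives the tetrasubstituted enolate regiospecifically (reductive alkylation), and the stereoelectronically preferred axial attack on the half-chair with equatorial isopropyl places allyl cis to isopropyl, which sets C1 with its methyl group on the β face.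

Step 3
Reactants: 5 (2R,5R)-2-allyl-2-methyl-5-(propan-2-yl)cyclohexan-1-one
Product: 6 (2R,5R)-2-methyl-5-(propan-2-yl)-2-[(E)-prop-1-en-1-yl]cyclohexan-1-one
Conditions: RuHCl(CO)(PPh3)3 (3 mol %), toluene, 110 °C
Reagents that add atoms: none
Why: Ruthenium hydride addition and elimination (allyl-to-propenyl isomerisation) moves the alkene one position inward, where it must stop because C1 is quaternary, and crowding favours the E isomer while no stereocentre is touched.

Step 4
Reactants: 6 (2R,5R)-2-methyl-5-(propan-2-yl)-2-[(E)-prop-1-en-1-yl]cyclohexan-1-one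
Product: 8 (2R,5S)-6-diazo-2-methyl-5-(propan-2-yl)-2-[(E)-prop-1-en-1-yl]cyclohexan-1-one, via trifluoroacetyl ketone 7 (not isolated)
Conditions: LiN(SiMe3)2, THF, −78 °C; CF3CO2CH2CF3; then MsN3, Et3N, H2O (1 equiv), MeCN, rt
Reagents that add atoms: methanesulfonyl azide, CS(=O)(=O)N=[N+]=[N-] (N2 of 8); 2,2,2-trifluoroethyl trifluoroacetate, O=C(OCC(F)(F)F)C(F)(F)F (CF3CO of 7 only)
Why: Detrifluoroacetylative diazo transfer (Danheiser form of the Regitz reaction) can act only at the CH2 between the carbonyl group and C4, because the other α-carbon is quaternary.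

Step 5
Reactants: 8 (2R,5S)-6-diazo-2-methyl-5-(propan-2-yl)-2-[(E)-prop-1-en-1-yl]cyclohexan-1-one
Product: 11 methyl (1S,2R,5S)-2-methyl-5-(propan-2-yl)-2-[(E)-prop-1-en-1-yl]cyclopentane-1-carboxylate, via ketene 9 (not isolated), via C5-epimeric ester 10 (not isolated)
Conditions: hν (Hg lamp, Pyrex), MeOH, rt; then NaOMe (0.2 equiv), MeOH, 65 °C
Reagents that add atoms: methanol, CO
Why: The photochemical Wolff rearrangement of the s-Z-locked cyclic diazoketone shifts quaternary C1 with retention onto the carbene carbon and contracts the ring to ring A, methanol adds to the ketene, and methoxide equilibration drains the cis ester into the isomer with the ester at C5 trans to isopropyl and propenyl (H5 α).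

Step 6
Reactants: 11 methyl (1S,2R,5S)-2-methyl-5-(propan-2-yl)-2-[(E)-prop-1-en-1-yl]cyclopentane-1-carboxylate
Product: 12 (1S,2R,5S)-2-methyl-5-(propan-2-yl)-2-[(E)-prop-1-en-1-yl]cyclopentane-1-carbaldehyde
Conditions: i-Bu2AlH (1.1 equiv), CH2Cl2, −78 °C; aq. potassium sodium tartrate
Reagents that add atoms: none
Why: Low-temperature i-Bu2AlH reduction of a hindered methyl ester is a standard route to the aldehyde, the crowding around C6 holds back over-reduction, and C5 already has its more stable configuration.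

Step 7
Reactants: 12 (1S,2R,5S)-2-methyl-5-(propan-2-yl)-2-[(E)-prop-1-en-1-yl]cyclopentane-1-carbaldehyde; 13 2-(trimethylsiloxy)buta-1,3-diene
Product: 14 (5S)-5-hydroxy-5-{(1S,2R,5S)-2-methyl-5-(propan-2-yl)-2-[(E)-prop-1-en-1-yl]cyclopentyl}pent-1-en-3-one
Conditions: BF3·OEt2 (1.05 equiv), CH2Cl2, −78 °C; aq. NaHCO3
Reagents that add atoms: 2-(trimethylsiloxy)buta-1,3-diene (13), C=CC(=C)O[Si](C)(C)C
Why: The open-transition-state Mukaiyama aldol addition follows the Felkin–Anh model with quaternary C1 as the large and C4 as the medium group, so C7 attacks anti to C1 and the new carbinol C6 gets the S configuration that becomes 6α-O in the bicycle.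

Step 8
Reactants: 14 (5S)-5-hydroxy-5-{(1S,2R,5S)-2-methyl-5-(propan-2-yl)-2-[(E)-prop-1-en-1-yl]cyclopentyl}pent-1-en-3-one; 15 2,2,2-trifluoroethyl isocyanate
Product: 16 (2,2,2-trifluoroethyl)carbamate of 14 at O6
Conditions: 15 (1.5 equiv), Bu2Sn(O2CC11H23)2 (5 mol %), toluene, rt to 40 °C
Reagents that add atoms: 2,2,2-trifluoroethyl isocyanate (15), O=C=NCC(F)(F)F
Why: Tin-catalysed addition of the alcohol to the isocyanate (urethane formation) is neutral, so retro-aldol cleavage, β-elimination and oxa-Michael closure of the hydroxy enone are not triggered and C6 keeps its configuration.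

Step 9
Reactants: 16 (2,2,2-trifluoroethyl)carbamate of 14 at O6
Product: 17 6α-[(2,2,2-trifluoroethyl)carbamoyloxy]-14-nor-4βH,5αH-dauc-9-en-8-one
Conditions: second-generation Hoveyda–Grubbs catalyst (5–10 mol %), toluene (2 mM), 80 °C
Reagents that add atoms: none
Why: Ring-closing metathesis joins C9 to C10 from two arms that stand trans on ring A and so suit a trans-fused seven-membered ring, the ring size enforces the Z alkene, and loss of propene drives the closure.

Step 10
Reactants: 17 6α-[(2,2,2-trifluoroethyl)carbamoyloxy]-14-nor-4βH,5αH-dauc-9-en-8-one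
Product: 18 8,8-ethylenedioxy-14-nor-4βH,5αH-dauc-9-en-6α-yl (2,2,2-trifluoroethyl)carbamate
Conditions: Me3SiOCH2CH2OSiMe3 (2 equiv), Me3SiOTf (5 mol %), CH2Cl2, −78 to −20 °C
Reagents that add atoms: 1,2-bis(trimethylsiloxy)ethane, C[Si](C)(C)OCCO[Si](C)(C)C
Why: Noyori ketalisation runs cold and without protic acid, which spares the β-carbamoyloxy ketone from elimination, and the alkene cannot migrate because C1 carries no hydrogen.

Step 11
Reactants: 18 8,8-ethylenedioxy-14-nor-4βH,5αH-dauc-9-en-6α-yl (2,2,2-trifluoroethyl)carbamate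
Product: 19 8,8-ethylenedioxy-9α,10α-dihydroxy-14-nor-4βH,5αH-daucan-6α-yl (2,2,2-trifluoroethyl)carbamate
Conditions: OsO4 (5 mol %), NMO (2 equiv), acetone–H2O, rt
Reagents that add atoms: N-methylmorpholine N-oxide, C[N+]1([O-])CCOCC1, and water, O (both oxygens are handed on through OsO4)
Why: Upjohn dihydroxylation adds both oxygens suprafacially, and the axial β-methyl group C15 on the neighbouring C1 shields the β face, so the 9α,10α-diol should result.

Step 12
Reactants: 19 8,8-ethylenedioxy-9α,10α-dihydroxy-14-nor-4βH,5αH-daucan-6α-yl (2,2,2-trifluoroethyl)carbamate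
Product: 20 8,8-ethylenedioxy-9α,10α-isopropylidenedioxy-14-nor-4βH,5αH-daucan-6α-yl (2,2,2-trifluoroethyl)carbamate
Conditions: Me2C(OMe)2, PPTS (10 mol %), CH2Cl2, rt
Reagents that add atoms: 2,2-dimethoxypropane, COC(C)(C)OC
Why: Acid-catalysed transketalisation closes a dioxolane on the cis-diol and leaves the carbamate N–H as the only site that a hypobromite can attack.

Step 13
Reactants: 20 8,8-ethylenedioxy-9α,10α-isopropylidenedioxy-14-nor-4βH,5αH-daucan-6α-yl (2,2,2-trifluoroethyl)carbamate
Product: 24 8,8-ethylenedioxy-9α,10α-isopropylidenedioxy-14-nor-5αH-daucane-4β,6α-diyl carbonate, via N-bromocarbamate 21 (not isolated), via tertiary C4 bromide 22 (not isolated), via cyclic iminocarbonate 23 (not isolated)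
Conditions: CH3CO2Br (1.1 equiv), CH2Cl2, 0 °C, dark; CBr4 (1 equiv), PhCF3, hν (tungsten lamp), rt; Ag2CO3 (1.5 equiv), CH2Cl2, rt; AcOH–H2O–THF, rt
Reagents that add atoms: water, O (carbonyl oxygen of 24); acetyl hypobromite, CC(=O)OBr (bromine of 21 and 22 only)
Why: Acetyl hypobromite turns the N–H of the trifluoroethyl carbamate into N–Br, light splits that bond, the electrophilic nitrogen radical takes H4β through a seven-membered transition state (1,6-transfer), and the C4 radical picks up bromine from CBr4 or from another N–Br and so carries the chain. This is the Hofmann–Löffler–Freytag manifold in its carbamate form for 1,3-diols, which is known to prefer tertiary C–H bonds. Ag2CO3 then removes bromide, the carbamate carbonyl oxygen closes the one new ring, a six-membered 1,3-dioxane, in a 6-exo-tet sense with SN1 timing, and mild acid exchanges the C=N of 23 for the C=O of 24. The only new stereocentre, C4, is fixed by the tether, since C6 stands on the β face of ring A and oxygen can arrive only there whichever bromide epimer ionises, which leaves isopropyl α. Site selectivity among the C–H bonds near O6 is needed and comes from the substrate: C1 and C8 bear no hydrogen, equatorial O6 is anti to both and gauche to C4, the isopropyl methine is one atom further out on the α face, and the CF3 group protects the tether itself. The new ring is cis-fused to ring A and trans-fused to ring B and must therefore close as a twist-boat, which the small C4–C5 torsion of ring A and the flexible seven-membered ring should allow.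

Step 14
Reactants: 24 8,8-ethylenedioxy-9α,10α-isopropylidenedioxy-14-nor-5αH-daucane-4β,6α-diyl carbonate
Product: 25 8,8-ethylenedioxy-9α,10α-isopropylidenedioxy-14-nor-5αH-daucane-4β,6α-diol
Conditions: K2CO3 (0.2 equiv), MeOH, rt
Reagents that add atoms: none
Why: Base-catalysed transesterification with methanol opens the strained cyclic carbonate without touching ketal or acetonide, no C–O bond to a stereocentre is broken, and the masked C8 ketone rules out β-elimination.

Step 15
Reactants: 25 8,8-ethylenedioxy-9α,10α-isopropylidenedioxy-14-nor-5αH-daucane-4β,6α-diol; 26 3-methylbutanoic (isovaleric) anhydride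
Product: 27 8,8-ethylenedioxy-4β-hydroxy-9α,10α-isopropylidenedioxy-14-nor-5αH-daucan-6α-yl 3-methylbutanoate
Conditions: 26 (1.5 equiv), DMAP (0.2 equiv), Et3N, CH2Cl2, rt
Reagents that add atoms: 3-methylbutanoic anhydride (26), CC(C)CC(=O)OC(=O)CC(C)C
Why: DMAP-catalysed acyl transfer distinguishes the secondary equatorial 6α-hydroxyl from the tertiary 4β-hydroxyl on steric grounds.

Step 16
Reactants: 27 8,8-ethylenedioxy-4β-hydroxy-9α,10α-isopropylidenedioxy-14-nor-5αH-daucan-6α-yl 3-methylbutanoate
Product: 28 4β-hydroxy-9α,10α-isopropylidenedioxy-8-oxo-14-nor-5αH-daucan-6α-yl 3-methylbutanoate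
Conditions: PPTS (0.2 equiv), acetone–H2O (20:1), 56 °C
Reagents that add atoms: water, O
Why: Mild acid-catalysed ketal hydrolysis in a large excess of acetone frees the C8 ketone while any opening of the 9,10-acetonide is reversed by the solvent, and the absence of base protects the β-acyloxy ketone from elimination.

Step 17
Reactants: 28 4β-hydroxy-9α,10α-isopropylidenedioxy-8-oxo-14-nor-5αH-daucan-6α-yl 3-methylbutanoate
Product: 29 4β-hydroxy-9α,10α-isopropylidenedioxy-5αH-dauc-8(14)-en-6α-yl 3-methylbutanoate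
Conditions: Zn, CH2Br2, TiCl4 (pre-aged in THF, excess), CH2Cl2, 0 °C to rt
Reagents that add atoms: dibromomethane, BrCBr
Why: The Lombardo form of the Takai methylenation uses a non-basic geminal dimetal reagent that converts hindered enolisable ketones into methylene compounds without β-elimination or epimerisation and leaves esters alone.

Step 18
Reactants: 29 4β-hydroxy-9α,10α-isopropylidenedioxy-5αH-dauc-8(14)-en-6α-yl 3-methylbutanoate
Product: 30 4β,9α,10α-trihydroxy-5αH-dauc-8(14)-en-6α-yl 3-methylbutanoate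
Conditions: AcOH–H2O (4:1), 40 °C
Reagents that add atoms: none
Why: Aqueous acetic acid hydrolyses the acetonide to the cis-diol under conditions too mild to ionise the tertiary or the allylic alcohol or to cleave the ester.

Step 19
Reactants: 30 4β,9α,10α-trihydroxy-5αH-dauc-8(14)-en-6α-yl 3-methylbutanoate
Product: 31 8α,14-epoxy-4β,9α,10α-trihydroxy-5αH-daucan-6α-yl 3-methylbutanoate (CNP0307265.1)
Conditions: VO(acac)2 (5 mol %), t-BuOOH (decane, 1.5 equiv), CH2Cl2, 0 °C
Reagents that add atoms: tert-butyl hydroperoxide, CC(C)(C)OO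
Why: Hydroxyl-directed vanadium-catalysed epoxidation binds the peroxide to the allylic 9α-hydroxyl, supported by the homoallylic 10α-hydroxyl, and hands oxygen to the α face of C8=C14, which sets C8 with the epoxide oxygen α.

## Compound list

1 | (R)-(−)-carvone | CC1=CC[C@H](CC1=O)C(C)=C | starting material
2 | (R)-carvotanacetone | CC1=CC[C@H](CC1=O)C(C)C | intermediate
3 | allyl bromide | C=CCBr | starting material
4 | lithium enolate of (5R)-2-methyl-5-isopropylcyclohexanone (tetrasubstituted enolate) | [Li+].[O-]C1=C(C)CC[C@@H](C(C)C)C1 | intermediate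
5 | (2R,5R)-2-allyl-2-methyl-5-(propan-2-yl)cyclohexan-1-one | C=CC[C@@]1(C)CC[C@@H](C(C)C)CC1=O | intermediate
6 | (2R,5R)-2-methyl-5-(propan-2-yl)-2-[(E)-prop-1-en-1-yl]cyclohexan-1-one | C/C=C/[C@@]1(C)CC[C@@H](C(C)C)CC1=O | intermediate
7 | 6-trifluoroacetyl derivative of 6 | C/C=C/[C@@]1(C)CC[C@@H](C(C)C)C(C(=O)C(F)(F)F)C1=O | intermediate
8 | (2R,5S)-6-diazo-2-methyl-5-(propan-2-yl)-2-[(E)-prop-1-en-1-yl]cyclohexan-1-one | C/C=C/[C@@]1(C)CC[C@@H](C(C)C)C(=[N+]=[N-])C1=O | intermediate
9 | ring-contracted cyclopentylidene ketene (C1 and C4 as in 8) | C/C=C/[C@@]1(C)CC[C@@H](C(C)C)C1=C=O | intermediate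
10 | methyl (1R,2R,5S)-2-methyl-5-(propan-2-yl)-2-[(E)-prop-1-en-1-yl]cyclopentane-1-carboxylate (ester cis to isopropyl) | C/C=C/[C@@]1(C)CC[C@@H](C(C)C)[C@H]1C(=O)OC | intermediate
11 | methyl (1S,2R,5S)-2-methyl-5-(propan-2-yl)-2-[(E)-prop-1-en-1-yl]cyclopentane-1-carboxylate | C/C=C/[C@@]1(C)CC[C@@H](C(C)C)[C@@H]1C(=O)OC | intermediate
12 | (1S,2R,5S)-2-methyl-5-(propan-2-yl)-2-[(E)-prop-1-en-1-yl]cyclopentane-1-carbaldehyde | C/C=C/[C@@]1(C)CC[C@@H](C(C)C)[C@@H]1C=O | intermediate
13 | 2-(trimethylsiloxy)buta-1,3-diene | C=CC(=C)O[Si](C)(C)C | starting material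
14 | (5S)-5-hydroxy-5-{(1S,2R,5S)-2-methyl-5-(propan-2-yl)-2-[(E)-prop-1-en-1-yl]cyclopentyl}pent-1-en-3-one | C/C=C/[C@@]1(C)CC[C@@H](C(C)C)[C@@H]1[C@@H](O)CC(=O)C=C | intermediate
15 | 2,2,2-trifluoroethyl isocyanate | O=C=NCC(F)(F)F | starting material
16 | (2,2,2-trifluoroethyl)carbamate of 14 at O6 | C/C=C/[C@@]1(C)CC[C@@H](C(C)C)[C@@H]1[C@@H](OC(=O)NCC(F)(F)F)CC(=O)C=C | intermediate
17 | 6α-[(2,2,2-trifluoroethyl)carbamoyloxy]-14-nor-4βH,5αH-dauc-9-en-8-one | FC(F)(F)CNC(=O)O[C@H]1CC(=O)C=C[C@@]2(C)CC[C@@H](C(C)C)[C@H]12 | intermediate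
18 | 8,8-ethylenedioxy-14-nor-4βH,5αH-dauc-9-en-6α-yl (2,2,2-trifluoroethyl)carbamate | FC(F)(F)CNC(=O)O[C@H]1CC2(OCCO2)C=C[C@@]3(C)CC[C@@H](C(C)C)[C@H]13 | intermediate
19 | 8,8-ethylenedioxy-9α,10α-dihydroxy-14-nor-4βH,5αH-daucan-6α-yl (2,2,2-trifluoroethyl)carbamate | FC(F)(F)CNC(=O)O[C@H]1CC2(OCCO2)[C@@H](O)[C@@H](O)[C@@]3(C)CC[C@@H](C(C)C)[C@H]13 | intermediate
20 | 8,8-ethylenedioxy-9α,10α-isopropylidenedioxy-14-nor-4βH,5αH-daucan-6α-yl (2,2,2-trifluoroethyl)carbamate (precursor of the key step) | FC(F)(F)CNC(=O)O[C@H]1CC2(OCCO2)[C@H]3OC(C)(C)O[C@H]3[C@@]4(C)CC[C@@H](C(C)C)[C@H]14 | intermediate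
21 | N-bromo derivative of 20 | FC(F)(F)CN(Br)C(=O)O[C@H]1CC2(OCCO2)[C@H]3OC(C)(C)O[C@H]3[C@@]4(C)CC[C@@H](C(C)C)[C@H]14 | intermediate
22 | 4-bromo derivative of 20 (both C4 epimers) | FC(F)(F)CNC(=O)O[C@H]1CC2(OCCO2)[C@H]3OC(C)(C)O[C@H]3[C@@]4(C)CCC(Br)(C(C)C)[C@H]14 | intermediate
23 | 4β,6α-cyclic N-(2,2,2-trifluoroethyl)iminocarbonate | FC(F)(F)CN=C1O[C@H]2CC3(OCCO3)[C@H]4OC(C)(C)O[C@H]4[C@@]5(C)CC[C@@](O1)(C(C)C)[C@H]25 | intermediate
24 | 8,8-ethylenedioxy-9α,10α-isopropylidenedioxy-14-nor-5αH-daucane-4β,6α-diyl carbonate (product of the key step) | O=C1O[C@H]2CC3(OCCO3)[C@H]4OC(C)(C)O[C@H]4[C@@]5(C)CC[C@@](O1)(C(C)C)[C@H]25 | intermediate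
25 | 8,8-ethylenedioxy-9α,10α-isopropylidenedioxy-14-nor-5αH-daucane-4β,6α-diol | O[C@H]1CC2(OCCO2)[C@H]3OC(C)(C)O[C@H]3[C@@]4(C)CC[C@@](O)(C(C)C)[C@H]14 | intermediate
26 | 3-methylbutanoic (isovaleric) anhydride | CC(C)CC(=O)OC(=O)CC(C)C | starting material
27 | 8,8-ethylenedioxy-4β-hydroxy-9α,10α-isopropylidenedioxy-14-nor-5αH-daucan-6α-yl 3-methylbutanoate | CC(C)CC(=O)O[C@H]1CC2(OCCO2)[C@H]3OC(C)(C)O[C@H]3[C@@]4(C)CC[C@@](O)(C(C)C)[C@H]14 | intermediate
28 | 4β-hydroxy-9α,10α-isopropylidenedioxy-8-oxo-14-nor-5αH-daucan-6α-yl 3-methylbutanoate | CC(C)CC(=O)O[C@H]1CC(=O)[C@H]2OC(C)(C)O[C@H]2[C@@]3(C)CC[C@@](O)(C(C)C)[C@H]13 | intermediate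
29 | 4β-hydroxy-9α,10α-isopropylidenedioxy-5αH-dauc-8(14)-en-6α-yl 3-methylbutanoate | CC(C)CC(=O)O[C@H]1CC(=C)[C@H]2OC(C)(C)O[C@H]2[C@@]3(C)CC[C@@](O)(C(C)C)[C@H]13 | intermediate
30 | 4β,9α,10α-trihydroxy-5αH-dauc-8(14)-en-6α-yl 3-methylbutanoate | CC(C)CC(=O)O[C@H]1CC(=C)[C@@H](O)[C@@H](O)[C@@]2(C)CC[C@@](O)(C(C)C)[C@H]12 | intermediate
31 | 8α,14-epoxy-4β,9α,10α-trihydroxy-5αH-daucan-6α-yl 3-methylbutanoate (CNP0307265.1) | CC(C)CC(=O)O[C@H]1C[C@]2(CO2)[C@@H](O)[C@@H](O)[C@@]2(C)CC[C@@](O)(C(C)C)[C@H]12 | target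

## Step count and risks

Total step count: 19. Longest linear sequence: 19 steps (1 to 31).

**Step 13.**
- What may go wrong: the hydrogen transfer may be slow, because equatorial O6 and H4β lie on opposite sides of the C4–C5–C6 plane. Chains would then be short, and bromine radicals could start to attack the C–H bonds next to the acetal oxygens.
- After ionisation, loss of a proton from C3, C5 or the isopropyl methine may also outrun closure to the twist-boat ring.
- Fallback: the relay is run from the 6β epimer, in which axial O6 is 1,3-syn to H4β and the carbonate closes as a chair, and C6 is corrected afterwards.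
- It sets out from 20. LiAlH4 (THF, reflux) removes the carbamate to give the 6α-alcohol F1, and Dess–Martin periodinane gives the 6-ketone F2.
- LiBH(s-Bu)3 attacks from the α face, the β face being covered by C15, to give the 6β-alcohol F3. Isocyanate 15 then gives the 6β-carbamate F4.
- The sequence of step 13 should give the 4β,6β-carbonate F5, and K2CO3 in methanol the 4β,6β-diol F6.
- Dess–Martin periodinane can touch only the secondary alcohol and gives the 4β-hydroxy-6-ketone F7.
- Evans–Saksena reduction with Me4NBH(OAc)3 (MeCN–AcOH, −20 °C), in which boron bound to O4 hands hydride to the β face of C6, comes back to the route at 25.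

**Step 9.**
- What may go wrong: initiation at the propenyl group next to quaternary C1 may be too slow. The catalyst would then decay, or the vinyl ketone would dimerise or polymerise before the ring closes.
- Fallback: C9=C10 is made by an intramolecular Horner–Wadsworth–Emmons reaction instead of metathesis, which also bypasses the sensitive vinyl ketone of steps 7 and 8.
- It sets out from 12. The dianion of dimethyl (2-oxopropyl)phosphonate (NaH, then n-BuLi, THF, −78 °C) adds through its terminal carbon in the Felkin–Anh sense to give the δ-hydroxy-β-ketophosphonate F8.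
- Isocyanate 15 under the conditions of step 8 gives the carbamate F9.
- Ozonolysis of the propenyl group (O3, CH2Cl2, −78 °C; Me2S) gives the C10 aldehyde F10.
- Masamune–Roush conditions (LiCl, i-Pr2NEt, MeCN, high dilution) close the ring and come back to the route at 17.

**Step 2.**
- What may go wrong: poor facial selectivity of the early, reactant-like alkylation transition state. Proton exchange between enolate and product may also lead to regioisomers and double allylation.
- Fallback: the quaternary centre is set under catalyst control by decarboxylative asymmetric allylic alkylation (Tsuji allylation).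
- It sets out from 2. Conjugate reduction with LiBH(s-Bu)3 (THF, −78 °C) and O-acylation of the enolate with allyl chloroformate give the allyl enol carbonate F11.
- Pd2(dba)3 with (R)-t-Bu-PHOX (toluene, rt) expels CO2 and recombines the enolate and the allyl fragment on the face chosen by the ligand. This comes back to the route at 5.

## Further compounds

F1 | step 13 | 8,8-ethylenedioxy-9α,10α-isopropylidenedioxy-14-nor-4βH,5αH-daucan-6α-ol | O[C@H]1CC2(OCCO2)[C@H]3OC(C)(C)O[C@H]3[C@@]4(C)CC[C@@H](C(C)C)[C@H]14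
F2 | step 13 | 8,8-ethylenedioxy-9α,10α-isopropylidenedioxy-14-nor-4βH,5αH-daucan-6-one | O=C1CC2(OCCO2)[C@H]3OC(C)(C)O[C@H]3[C@@]4(C)CC[C@@H](C(C)C)[C@H]14
F3 | step 13 | 8,8-ethylenedioxy-9α,10α-isopropylidenedioxy-14-nor-4βH,5αH-daucan-6β-ol | O[C@@H]1CC2(OCCO2)[C@H]3OC(C)(C)O[C@H]3[C@@]4(C)CC[C@@H](C(C)C)[C@H]14
F4 | step 13 | 6β-(2,2,2-trifluoroethyl)carbamate of F3 | FC(F)(F)CNC(=O)O[C@@H]1CC2(OCCO2)[C@H]3OC(C)(C)O[C@H]3[C@@]4(C)CC[C@@H](C(C)C)[C@H]14
F5 | step 13 | 8,8-ethylenedioxy-9α,10α-isopropylidenedioxy-14-nor-5αH-daucane-4β,6β-diyl carbonate | O=C1O[C@@H]2CC3(OCCO3)[C@H]4OC(C)(C)O[C@H]4[C@@]5(C)CC[C@@](O1)(C(C)C)[C@H]25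
F6 | step 13 | 8,8-ethylenedioxy-9α,10α-isopropylidenedioxy-14-nor-5αH-daucane-4β,6β-diol | O[C@@H]1CC2(OCCO2)[C@H]3OC(C)(C)O[C@H]3[C@@]4(C)CC[C@@](O)(C(C)C)[C@H]14
F7 | step 13 | 8,8-ethylenedioxy-4β-hydroxy-9α,10α-isopropylidenedioxy-14-nor-5αH-daucan-6-one | O=C1CC2(OCCO2)[C@H]3OC(C)(C)O[C@H]3[C@@]4(C)CC[C@@](O)(C(C)C)[C@H]14
F8 | step 9 | dimethyl {(4S)-4-hydroxy-4-[ring A of 12]-2-oxobutyl}phosphonate | C/C=C/[C@@]1(C)CC[C@@H](C(C)C)[C@@H]1[C@@H](O)CC(=O)CP(=O)(OC)OC
F9 | step 9 | (2,2,2-trifluoroethyl)carbamate of F8 at O6 | C/C=C/[C@@]1(C)CC[C@@H](C(C)C)[C@@H]1[C@@H](OC(=O)NCC(F)(F)F)CC(=O)CP(=O)(OC)OC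
F10 | step 9 | C10 aldehyde from F9 (formyl in place of propenyl at C1) | O=C[C@@]1(C)CC[C@@H](C(C)C)[C@@H]1[C@@H](OC(=O)NCC(F)(F)F)CC(=O)CP(=O)(OC)OC
F11 | step 2 | allyl (5R)-2-methyl-5-(propan-2-yl)cyclohex-1-en-1-yl carbonate | C=CCOC(=O)OC1=C(C)CC[C@@H](C(C)C)C1
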